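If starting material, target and isomer of the product A exchange faster than material enters or leaves them, the target's share of that trio follows from statistical weights, whatever the rate constants are.

solid substrate 20 mM; free catalyst 2.0 mM; time 10 d

    starting material ⇌ target (K1 = 0.47, k1 = 0.017 h⁻¹)
    starting material + free catalyst ⇌ isomer of the product A + free catalyst, rate k2*[starting material]*[free catalyst] forward; the back reaction follows from the equilibrium constant (K2 = 1.9, k2 = 13 M⁻¹ h⁻¹)
    starting material ⇌ isomer of the product B (K3 = 11, k3 = 0.0070 h⁻¹)
    solid substrate ⇌ starting material, rate k4*(cs4 - [starting material]) while solid is left; crystals form when [starting material] > cs4 (cs4 = 9.7 mM, k4 = 0.019 h⁻¹)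
    starting material + free catalyst → spent catalyst (k5 = 0.34 M⁻¹ h⁻¹)

1. amount of target at 10 d, in percent of the solid substrate charged
2. concentration of starting material in solution at 2.5 d, in percent of saturation
3. the change that raises the amount of target at 10 d, in percent of the solid substrate charged most ("none" if none brings more than 2 percentage points) (larch / maple / ash / none)
4. amount of target at 10 d, in percent of the solid substrate charged, after larch

- larch: doubling the amount of free catalyst, all else as stated
- maple: doubling the solubility in step 4, all else as stated
- ash: doubling the dissolution coefficient of step 4, all else as stated

- solid substrate is a solid; its amount is given per volume of the solution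
- at the start none of the solid substrate is in solution
- starting material means what is dissolved; the solid is not counted in it
- run time (flask): 10 d

1. Zero of the scale. In the flask, the exchange with target relaxes with half-life 0.543 d and the catalysed step, with the catalyst as charged, has forward half-life 1.1 d, both shorter than the relaxation half-life 3.78 d of the leak to isomer of the product B. So I took the trio as a pre-equilibrated pool with weights unity, 0.47 and 1.9. The target's equilibrium fraction of it, the weight share φ, is 13.9%. Neither catalyst, solubility nor dissolution coefficient stands in φ.

2. Base flask. The pseudo-first-order catalysed drain is 0.0260 h⁻¹. Balancing dissolution against this drain plus the leak put starting material at a fraction g of saturation, 36.5%, my figure for sat at 2.5 d. Holding g constant, I reckoned that the solid lasted τ = 7.12 d, less than the run. Neglecting the way back, I put the pool's leak at λ = 0.0499 d⁻¹. Taking dissolution as even over τ, I gave the mean dissolved parcel an age of 6.44 d, so I reckoned y = φ·exp(−λ·age) = 10.1%.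

3. Larch. Catalyst raises the drain and shortens τ to 5.98 d, giving 9.83%, which is my yb.

4. Maple. Here τ becomes 3.56 d, giving 9.26%.

5. Ash. Here τ becomes 4.86 d, giving 9.56%.

In my reckoning each change dissolved the solid sooner and left the pool longer to leak, so each figure fell below my base figure, and I answered none.

The forecast gave y 10%, sat 35.5%, best none and yb 9.3%, below my larch figure, holding that “Faster dissolution (ash, maple) only brings the peak earlier”.

The simulation gave y 9.68%, sat 35.9%, best none and yb 9.31%, with changes of −0.37 percentage points for larch, −1.4 points for maple and −1.2 points for ash.

At 10.0 d the flask held 0% solid substrate, and its trio summed to 66.6% of the charge. φ times that is 9.26%, against 9.68% target read. The neighbouring flask, charged with 80 mM of solid substrate, still held 69.0% of it as solid at 10.0 d. Its trio summed to 21.9% of its own charge, and φ times that is 3.04%. The neighbouring flask held 3.31% target.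

(All constants stand for no real mixture; the result is computed.)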